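## Retrosynthetic overview

1. Target 20 ← desilylation ← Cr(II) macro-allylation/lactonisation that forms C6–C7, sets C6/C7 and closes the ten-membered carbocycle and the γ-lactone last (17 → 19).
2. Allylic bromide 17 ← C7 dimethyl acetal (unmasked to the aldehyde, then an acrylate unit from methyl propiolate and bromide transposition).
3. 3(2H)-Furanone plus (Z)-enal ← one-flask oxidative ring transposition of 2-alkynylfuran carbinol 11; the furan is a masked (Z)-C3–C6 ene-dicarbonyl.
4. 11 ← Sonogashira union of alkyne 7 with iodofuran 10; C10 ← chelation-controlled ethynyl addition; C8/C9 ← amine-catalysed syn-aldol of two achiral partners (first stereocentres).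
5. Ring order: furanone (step 9), then carbocycle and lactone together (step 13).

Assumption/convention: 1-[(4-methoxybenzyl)oxy]propan-2-one (1) is taken as a catalogue compound; locants C1–C15 are the germacrane positions of the target (C1 ketone, C3/C10 ether carbons of the furanone, C6 lactone carbinol, C8 methacrylate, C9 isovalerate, C15 CH2OH).

## Route

Step 1
Reactants: 1 1-[(4-methoxybenzyl)oxy]propan-2-one; 2 2,2-dimethoxyacetaldehyde
Product: 3 syn-aldol adduct
Conditions: O-tert-butyl-L-threonine (20 mol %), NMP/H2O (97:3), 4 °C, 72 h (1 in 3-fold excess; 2 as the 60 % aqueous solution)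
Reagents that add atoms: none
Why: Primary-amine (enamine) catalysed direct syn-aldol reaction in which the amino acid forms the hydrogen-bonded (Z)-enamine on the oxygenated side of 1 and its carboxylic acid steers the aldehyde to one face, so C8 and C9 are set syn (3R,4R, by analogy with L-amino-acid catalysts) from achiral materials.

Step 2
Reactants: 3 syn-aldol adduct
Product: 4 ethynyl diol
Conditions: MgBr2·OEt2, CH2Cl2, −78 °C; HC≡CMgBr (3.5 equiv), THF, −78 → −20 °C
Reagents that add atoms: ethynylmagnesium bromide C#C[Mg]Br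
Why: Cram-chelate-controlled Grignard addition in which magnesium bridges the ketone and the α-OPMB oxygen and the acetylide attacks anti to the C8 chain, giving the 9,10-syn tertiary alcohol (C10) after one equivalent has deprotonated 8-OH.

Step 3
Reactants: 4 ethynyl diol
Product: 5 8-O-methacrylate
Conditions: methacrylic anhydride, Et3N, DMAP (cat.), CH2Cl2, 0 °C
Reagents that add atoms: methacrylic anhydride CC(=C)C(=O)OC(=O)C(C)=C
Why: DMAP-catalysed acylation takes only the secondary 8-OH because the tertiary propargylic 10-OH does not react under these conditions.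

Step 4
Reactants: 5 8-O-methacrylate
Product: 6 9,10-diol
Conditions: DDQ, CH2Cl2/pH 7 buffer (10:1), 0 °C → rt
Reagents that add atoms: none
Why: Oxidative PMB ether cleavage (hydride abstraction by DDQ, hydrolysis of the oxocarbenium ion) frees O9 alone and leaves the esters, alkyne and acetal untouched.

Step 5
Reactants: 6 9,10-diol
Product: 7 diester alkyne
Conditions: isovaleric anhydride, DMAP, pyridine, CH2Cl2, −20 → 0 °C
Reagents that add atoms: isovaleric anhydride CC(C)CC(=O)OC(=O)CC(C)C
Why: Steglich-type acylation of the only secondary hydroxyl puts the isovalerate on O9, run cold so that acylation outruns 8→9 acyl migration, while the tertiary 10-OH stays free.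

Step 6
Reactants: 8 furan-3-ylmethanol
Product: 9 (2-iodofuran-3-yl)methanol
Conditions: n-BuLi (2.2 equiv), THF, −78 → 0 °C; I2, −78 °C
Reagents that add atoms: iodine II
Why: Directed ortho-lithiation in which the lithium alkoxide guides the second equivalent of base to C2 of the furan, and iodine quenches the dianion there.

Step 7
Reactants: 9 (2-iodofuran-3-yl)methanol
Product: 10 iodofuran silyl ether
Conditions: TBDPSCl, imidazole, DMF, rt
Reagents that add atoms: tert-butyl(chloro)diphenylsilane CC(C)(C)[Si](Cl)(c1ccccc1)c1ccccc1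
Why: Standard silylation of the primary alcohol; the robust TBDPS group survives steps 8–13 and keeps O15 from cyclising onto the later C6 aldehyde.

Step 8
Reactants: 7 diester alkyne; 10 iodofuran silyl ether
Product: 11 alkynylfuran
Conditions: Pd(PPh3)2Cl2 (5 mol %), CuI (10 mol %), i-Pr2NH, THF, rt
Reagents that add atoms: none
Why: Sonogashira coupling of the terminal alkyne with the 2-iodofuran joins C2 to C3 under mild amine base that leaves the tertiary alcohol, acetal and both esters intact.

Step 9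
Reactants: 11 alkynylfuran
Product: 13 furanone enal acetal, via keto-enal 12 (not isolated)
Conditions: DMDO (1.1 equiv, acetone), CH2Cl2, −40 → 0 °C; then AuCl3 (5 mol %), H2O (2 equiv), rt
Reagents that add atoms: dimethyldioxirane CC1(C)OO1
Why: Proposed new method: a one-flask oxidative furan→3(2H)-furanone ring transposition in which the dioxirane epoxidises the furan and the epoxide opens to the (Z)-ene-dicarbonyl γ-hydroxy ynone 12 (closest known type: dioxirane or NBS opening of furans to cis-enediones), after which Au(III) π-activates the ynone so that water adds at C1 and the 10-OH closes on C3 with loss of water (closest known type: Au-catalysed cyclisation of γ-hydroxyalkynones to 3(2H)-furanones); the furan oxygen thus becomes the C6 aldehyde oxygen, the tertiary hydroxyl becomes the furanone ring oxygen, the 4Z geometry is inherited from the furan and C10 is not touched.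

Step 10
Reactants: 13 furanone enal acetal
Product: 14 furanone dialdehyde
Conditions: TESOTf, 2,4,6-collidine, CH2Cl2, 0 °C; then H2O
Reagents that add atoms: water O
Why: Chemoselective non-protic deacetalisation in which the silyl triflate ionises the dimethyl acetal, collidine traps the oxocarbenium ion as a pyridinium salt and water releases the C7 aldehyde, so the Z-enal, furanone and silyl ether never meet aqueous acid (with O10 already in the furanone no lactol can form).

Step 11
Reactants: 14 furanone dialdehyde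
Product: 15 allylic alcohol
Conditions: methyl propiolate, DIBAL-H, HMPA, THF, 0 °C; then 14 (1.3 equiv of the vinylalane), −40 → −10 °C; Rochelle salt
Reagents that add atoms: methyl propiolate C#CC(=O)OC
Why: Vinylalumination (a non-basic Morita–Baylis–Hillman surrogate) in which the α-alumino acrylate adds 1,2 to the strongly activated α-acyloxy aldehyde faster than to the cross-conjugated β,β-disubstituted enal or the esters, and the new carbinol centre needs no control because step 12 erases it.

Step 12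
Reactants: 15 allylic alcohol
Product: 17 allylic bromide, via mesylate 16 (not isolated)
Conditions: MsCl, Et3N, CH2Cl2, −40 °C; then LiBr, THF, −40 → 0 °C
Reagents that add atoms: methanesulfonyl chloride CS(=O)(=O)Cl (atoms only in 16); lithium bromide [Li+].[Br-]
Why: Mesylation followed by SN2′ attack of bromide (allylic transposition) gives the thermodynamically preferred (Z)-2-(bromomethyl)enoate with C8 trans to the ester, without touching C8.

Step 13
Reactants: 17 allylic bromide
Product: 19 silyl-protected macrolactone, via hydroxy ester 18 (not isolated)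
Conditions: CrCl2 (6 equiv), THF, 25 °C, slow addition to 2 mM; aq. NH4Cl, then PPTS (cat.), CH2Cl2
Reagents that add atoms: none
Why: Intramolecular Nozaki–Hiyama allylation in which the allylchromium(III) adds through C7 to the C6 aldehyde via a chair transition state with the C8 chain pseudo-equatorial (anti addition, hence the 6,7-trans lactone) on the enal face anti to the 8-acyloxy group, setting C6 (R) and C7 (S) together, after which the C6 alkoxide closes the γ-lactone on the methyl ester.

Step 14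
Reactants: 19 silyl-protected macrolactone
Product: 20 CNP0552093.1
Conditions: HF·pyridine, pyridine/THF, 0 °C → rt
Reagents that add atoms: none
Why: Buffered fluoride cleavage of the Si–O bond frees the C15 hydroxyl and leaves the α-methylene lactone, both esters and the furanone untouched.

## Compound list

1 | 1-[(4-methoxybenzyl)oxy]propan-2-one | CC(=O)COCc1ccc(OC)cc1 | starting material
2 | 2,2-dimethoxyacetaldehyde | COC(OC)C=O | starting material
3 | (3R,4R)-4-hydroxy-5,5-dimethoxy-3-[(4-methoxybenzyl)oxy]pentan-2-one | COC(OC)[C@H](O)[C@@H](OCc1ccc(OC)cc1)C(C)=O | intermediate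
4 | (2R,3R,4R)-1,1-dimethoxy-3-[(4-methoxybenzyl)oxy]-4-methylhex-5-yne-2,4-diol | COC(OC)[C@H](O)[C@@H](OCc1ccc(OC)cc1)[C@](C)(O)C#C | intermediate
5 | (2R,3R,4R)-4-hydroxy-1,1-dimethoxy-3-[(4-methoxybenzyl)oxy]-4-methylhex-5-yn-2-yl 2-methylprop-2-enoate | COC(OC)[C@H](OC(=O)C(C)=C)[C@@H](OCc1ccc(OC)cc1)[C@](C)(O)C#C | intermediate
6 | (2R,3R,4R)-3,4-dihydroxy-1,1-dimethoxy-4-methylhex-5-yn-2-yl 2-methylprop-2-enoate | COC(OC)[C@H](OC(=O)C(C)=C)[C@@H](O)[C@](C)(O)C#C | intermediate
7 | (2R,3R,4R)-4-hydroxy-1,1-dimethoxy-4-methyl-3-[(3-methylbutanoyl)oxy]hex-5-yn-2-yl 2-methylprop-2-enoate | COC(OC)[C@H](OC(=O)C(C)=C)[C@@H](OC(=O)CC(C)C)[C@](C)(O)C#C | intermediate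
8 | furan-3-ylmethanol | OCc1ccoc1 | starting material
9 | (2-iodofuran-3-yl)methanol | OCc1ccoc1I | intermediate
10 | tert-butyl[(2-iodofuran-3-yl)methoxy]diphenylsilane | CC(C)(C)[Si](OCc1ccoc1I)(c1ccccc1)c1ccccc1 | intermediate
11 | (2R,3R,4R)-6-[3-({[tert-butyl(diphenyl)silyl]oxy}methyl)furan-2-yl]-4-hydroxy-1,1-dimethoxy-4-methyl-3-[(3-methylbutanoyl)oxy]hex-5-yn-2-yl 2-methylprop-2-enoate | COC(OC)[C@H](OC(=O)C(C)=C)[C@@H](OC(=O)CC(C)C)[C@](C)(O)C#Cc1occc1CO[Si](C(C)(C)C)(c1ccccc1)c1ccccc1 | intermediate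
12 | (2Z,7R,8R,9R)-3-({[tert-butyl(diphenyl)silyl]oxy}methyl)-7-hydroxy-10,10-dimethoxy-7-methyl-4-oxodec-2-en-5-ynal, 9-O-methacrylate 8-O-(3-methylbutanoate) | COC(OC)[C@H](OC(=O)C(C)=C)[C@@H](OC(=O)CC(C)C)[C@](C)(O)C#CC(=O)/C(CO[Si](C(C)(C)C)(c1ccccc1)c1ccccc1)=C\C=O | intermediate (not isolated)
13 | (1R,2R)-1-{(2S)-5-[(1Z)-1-({[tert-butyl(diphenyl)silyl]oxy}methyl)-3-oxoprop-1-en-1-yl]-2-methyl-3-oxo-2,3-dihydrofuran-2-yl}-3,3-dimethoxy-2-[(2-methylprop-2-enoyl)oxy]propyl 3-methylbutanoate | COC(OC)[C@H](OC(=O)C(C)=C)[C@@H](OC(=O)CC(C)C)[C@]1(C)OC(=CC1=O)/C(CO[Si](C(C)(C)C)(c2ccccc2)c2ccccc2)=C\C=O | intermediate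
14 | (1R,2R)-1-{(2S)-5-[(1Z)-1-({[tert-butyl(diphenyl)silyl]oxy}methyl)-3-oxoprop-1-en-1-yl]-2-methyl-3-oxo-2,3-dihydrofuran-2-yl}-2-[(2-methylprop-2-enoyl)oxy]-3-oxopropyl 3-methylbutanoate | O=C[C@H](OC(=O)C(C)=C)[C@@H](OC(=O)CC(C)C)[C@]1(C)OC(=CC1=O)/C(CO[Si](C(C)(C)C)(c2ccccc2)c2ccccc2)=C\C=O | intermediate
15 | methyl (4S,5R)-5-{(2S)-5-[(1Z)-1-({[tert-butyl(diphenyl)silyl]oxy}methyl)-3-oxoprop-1-en-1-yl]-2-methyl-3-oxo-2,3-dihydrofuran-2-yl}-3-hydroxy-2-methylidene-4-[(2-methylprop-2-enoyl)oxy]-5-[(3-methylbutanoyl)oxy]pentanoate (C3 epimer mixture) | C=C(C(=O)OC)C(O)[C@H](OC(=O)C(C)=C)[C@@H](OC(=O)CC(C)C)[C@]1(C)OC(=CC1=O)/C(CO[Si](C(C)(C)C)(c2ccccc2)c2ccccc2)=C\C=O | intermediate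
16 | 3-O-methanesulfonate of 15 (C3 epimer mixture) | C=C(C(=O)OC)C(OS(C)(=O)=O)[C@H](OC(=O)C(C)=C)[C@@H](OC(=O)CC(C)C)[C@]1(C)OC(=CC1=O)/C(CO[Si](C(C)(C)C)(c2ccccc2)c2ccccc2)=C\C=O | intermediate (not isolated)
17 | methyl (2Z,4S,5R)-2-(bromomethyl)-5-{(2S)-5-[(1Z)-1-({[tert-butyl(diphenyl)silyl]oxy}methyl)-3-oxoprop-1-en-1-yl]-2-methyl-3-oxo-2,3-dihydrofuran-2-yl}-4-[(2-methylprop-2-enoyl)oxy]-5-[(3-methylbutanoyl)oxy]pent-2-enoate | BrC/C(C(=O)OC)=C\[C@H](OC(=O)C(C)=C)[C@@H](OC(=O)CC(C)C)[C@]1(C)OC(=CC1=O)/C(CO[Si](C(C)(C)C)(c2ccccc2)c2ccccc2)=C\C=O | intermediate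
18 | methyl (4Z,6R,7S,8S,9R,10S)-15-{[tert-butyl(diphenyl)silyl]oxy}-6-hydroxy-8-(methacryloyloxy)-9-[(3-methylbutanoyl)oxy]-1-oxo-3,10-epoxygermacra-2,4,11(13)-trien-12-oate | C=C(C)C(=O)O[C@H]1[C@@H](C(=C)C(=O)OC)[C@H](O)/C=C(/CO[Si](C(C)(C)C)(c3ccccc3)c3ccccc3)C2=CC(=O)[C@@](C)(O2)[C@@H]1OC(=O)CC(C)C | intermediate (not isolated)
19 | 15-O-tert-butyldiphenylsilyl ether of 20: (4Z,6R,7S,8S,9R,10S)-15-silyloxy-8-(methacryloyloxy)-9-[(3-methylbutanoyl)oxy]-1-oxo-3,10-epoxygermacra-2,4,11(13)-trien-12,6-olide | C=C(C)C(=O)O[C@H]1[C@H]2C(=C)C(=O)O[C@@H]2/C=C(/CO[Si](C(C)(C)C)(c3ccccc3)c3ccccc3)C2=CC(=O)[C@@](C)(O2)[C@@H]1OC(=O)CC(C)C | intermediate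
20 | CNP0552093.1: (4Z,6R,7S,8S,9R,10S)-15-hydroxy-8-(2-methylprop-2-enoyloxy)-9-(3-methylbutanoyloxy)-1-oxo-3,10-epoxygermacra-2,4,11(13)-trien-12,6-olide | C=C(C)C(=O)O[C@H]1[C@H]2C(=C)C(=O)O[C@@H]2/C=C(/CO)C2=CC(=O)[C@@](C)(O2)[C@@H]1OC(=O)CC(C)C | target

## Step count and risks

Total steps: 14. Longest linear sequence: 12 (steps 1–5 and 8–14; steps 6–7 make the furan fragment).

Steps most likely to fail:

Step 9 (the proposed new one-flask ring transposition). Gold may be inhibited, or the Z-enal may not survive the hydrative cyclisation. The fallback uses only known reaction types and hydrates the alkyne before the furan is opened. It sets out from 11: silver-catalysed CO2-relay hydration of the tertiary propargylic alcohol (AgOAc, DBU, CO2, wet MeCN) forms the alkylidene cyclic carbonate F1, which is hydrolysed in the same pot to the α-hydroxy ketone F2. Buffered NBS oxidation (NaHCO3, THF/H2O, 0 °C) then opens the furan to the (Z)-configured hydroxy diketone enal F3. Its acid-catalysed cyclodehydration (PPTS, CH2Cl2), the classical 3(2H)-furanone synthesis from α′-hydroxy-1,3-diketones, brings the route back at 13.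

Step 13 (Cr(II) macrocyclisation onto the furanone-bearing enal). The ring closure may fail for strain, reduction of the enal may compete, or the wrong C6/C7 diastereomer may form. The fallback replaces the reductive organochromium closure with a Lewis-acid allylstannane closure. It sets out from 17: hexabutylditin with Pd(0) gives the allylstannane F4, which is cyclised with BF3·OEt2 at −78 °C under high dilution (open transition state, no reductant) to the hydroxy ester 18. Lactonisation with PPTS brings the route back at 19.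

Step 11 (chemoselective vinylalumination of a dialdehyde that also carries a β-acyloxy group). The enal may be attacked too, or the aluminium reagent may cause elimination. The fallback is the amine-catalysed Morita–Baylis–Hillman reaction of 14 with methyl acrylate (3-hydroxyquinuclidine, MeOH/THF, rt), a nucleophilic-catalysis mechanism that engages only the unconjugated, activated aldehyde. It sets out from 14 and comes back at 15, and it makes no new compound (F0).

Further compounds
F1 | step 9 | cyclic carbonate of 11 spanning O10 and C1: (2R,3R)-3-[(4S,5Z)-5-{[3-({[tert-butyl(diphenyl)silyl]oxy}methyl)furan-2-yl]methylidene}-4-methyl-2-oxo-1,3-dioxolan-4-yl]-1,1-dimethoxy-3-[(3-methylbutanoyl)oxy]propan-2-yl 2-methylprop-2-enoate | COC(OC)[C@H](OC(=O)C(C)=C)[C@@H](OC(=O)CC(C)C)[C@]1(C)OC(=O)O/C1=C\c1occc1CO[Si](C(C)(C)C)(c1ccccc1)c1ccccc1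
F2 | step 9 | α-hydroxy ketone: (2R,3R,4S)-6-[3-({[tert-butyl(diphenyl)silyl]oxy}methyl)furan-2-yl]-4-hydroxy-1,1-dimethoxy-4-methyl-3-[(3-methylbutanoyl)oxy]-5-oxohexan-2-yl 2-methylprop-2-enoate | COC(OC)[C@H](OC(=O)C(C)=C)[C@@H](OC(=O)CC(C)C)[C@](C)(O)C(=O)Cc1occc1CO[Si](C(C)(C)C)(c1ccccc1)c1ccccc1
F3 | step 9 | hydroxy diketone enal: (2Z,7S,8R,9R)-3-({[tert-butyl(diphenyl)silyl]oxy}methyl)-7-hydroxy-10,10-dimethoxy-7-methyl-4,6-dioxodec-2-enal, 9-O-methacrylate 8-O-(3-methylbutanoate) | COC(OC)[C@H](OC(=O)C(C)=C)[C@@H](OC(=O)CC(C)C)[C@](C)(O)C(=O)CC(=O)/C(CO[Si](C(C)(C)C)(c1ccccc1)c1ccccc1)=C\C=O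
F0 | step 11 | none | none
F4 | step 13 | allylstannane: methyl (2Z,4S,5R)-5-{(2S)-5-[(1Z)-1-({[tert-butyl(diphenyl)silyl]oxy}methyl)-3-oxoprop-1-en-1-yl]-2-methyl-3-oxo-2,3-dihydrofuran-2-yl}-4-[(2-methylprop-2-enoyl)oxy]-5-[(3-methylbutanoyl)oxy]-2-[(tributylstannyl)methyl]pent-2-enoate | CCCC[Sn](CCCC)(CCCC)C/C(C(=O)OC)=C\[C@H](OC(=O)C(C)=C)[C@@H](OC(=O)CC(C)C)[C@]1(C)OC(=CC1=O)/C(CO[Si](C(C)(C)C)(c2ccccc2)c2ccccc2)=C\C=O
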